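**Plan**
- Retrosynthesis first re-attaches the silicon-based groups on the C5 and C4' phenols, then cuts ring A at C4a–C5 and C6–C7 (chroman numbering, ring B primed).
- Ring A carries oxygen at C5, C7 and C8a (O1 of the pyran) and the acyl chain at C6. C7–C8–C8a–C4a is therefore a 1,1,3-trioxygenated diene whose enol ether is the pyran ring, and C5–C6 is an alkoxy-substituted acyl alkyne.
- The ynone is cut at the carbonyl–alkyne bond (Weinreb amide plus lithium alkynyl ether) and ring B at the aryl–prenyl bond. The diene is cut at C8–C8a (lactone plus methyl acetate enolate) and traced to ethyl 5-oxohexanoate.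
- Forward: the pyran ring is made first (lactone, ylidene ester, silyl ketene acetal diene); the ring B chain is prenylated, silylated and converted into the ynone; benzannulation then builds ring A and joins the halves.
- The C5 oxygen is carried as a 2-(trimethylsilyl)ethyl ether, so one fluoride treatment frees both protected phenols without acid near the prenyl group.
- The target has no stereocentre; the regiochemistry of ring A follows from the polarity of diene and ynone.

Key step: step 10

Assumption: the target is achiral, and the alkene geometries drawn for the ylidene ester, the ketene acetal and the dichlorovinyl ether are the expected ones but are immaterial, since all three double bonds are consumed later.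

**Step 1**
Reactants: 1 ethyl 5-oxohexanoate
Product: 3 6,6-dimethyloxan-2-one, via hydroxy ester 2 (not isolated)
Conditions: MeMgBr (1.05 equiv), THF, −78 → −20 °C; 1 M HCl; then TsOH·H2O (cat.), CH2Cl2, rt
Reagents that add atoms: methylmagnesium bromide, C[Mg]Br
Why: Grignard addition at −78 °C should take the ketone in preference to the ethyl ester, and the tertiary hydroxy ester then lactonises to the six-membered ring under acid catalysis, helped by the gem-dimethyl group.

**Step 2**
Reactants: 3 6,6-dimethyloxan-2-one; 4 methyl acetate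
Product: 5 methyl 2-(2-hydroxy-6,6-dimethyloxan-2-yl)acetate (racemic lactol)
Conditions: 4, LiN(iPr)2 (2.2 equiv), THF, −78 °C; then 3, −78 °C; AcOH
Reagents that add atoms: none
Why: Claisen-type addition of an ester lithium enolate to a lactone stops at the tetrahedral adduct at −78 °C and gives the β-keto ester in its ring-closed hemiketal form; the hemiketal carbon is racemic and disappears in step 3.

**Step 3**
Reactants: 5 methyl 2-(2-hydroxy-6,6-dimethyloxan-2-yl)acetate
Product: 6 methyl (2E)-2-(6,6-dimethyloxan-2-ylidene)acetate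
Conditions: MsCl, Et3N, CH2Cl2, 0 °C → rt
Reagents that add atoms: none
Why: Sulfonylation of the lactol hydroxyl followed by elimination through the oxocarbenium ion (lactol dehydration) should give the conjugated exocyclic enol ether ester without acid that could ionise the tertiary ether carbon; any Z or endocyclic isomer gives the same dienolate in step 4.

**Step 4**
Reactants: 6 methyl (2E)-2-(6,6-dimethyloxan-2-ylidene)acetate
Product: 7 [(1Z)-2-(6,6-dimethyl-5,6-dihydro-4H-pyran-2-yl)-1-methoxyethenyl]oxy-trimethylsilane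
Conditions: LiN(iPr)2 (1.1 equiv), THF, −78 °C; Me3SiCl, −78 → 0 °C; pentane, filtration under Ar, used crude
Reagents that add atoms: chlorotrimethylsilane, C[Si](C)(C)Cl
Why: γ-Deprotonation of a β-alkoxy enoate at the ring CH2 gives the extended dienolate, and O-silylation gives the silyl ketene acetal with the double bond inside the pyran, the standard preparation of 1-alkoxy-1-silyloxy-3-oxygenated butadienes.

**Step 5**
Reactants: 8 methyl 3-(4-hydroxyphenyl)propanoate; 9 1-bromo-3-methylbut-2-ene (prenyl bromide)
Product: 10 methyl 3-[4-hydroxy-3-(3-methylbut-2-en-1-yl)phenyl]propanoate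
Conditions: NaH (1.0 equiv), toluene, 0 °C; then 9, 0 °C → rt
Reagents that add atoms: none
Why: In a non-coordinating solvent the tight sodium phenoxide ion pair should be alkylated at the ortho carbon by the primary allylic bromide (ortho C-alkylation of a phenoxide); the para position is blocked and the two ortho positions are equivalent.

**Step 6**
Reactants: 10 methyl 3-[4-hydroxy-3-(3-methylbut-2-en-1-yl)phenyl]propanoate
Product: 11 methyl 3-[4-(tert-butyldimethylsilyloxy)-3-(3-methylbut-2-en-1-yl)phenyl]propanoate
Conditions: TBSCl, imidazole, DMF, rt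
Reagents that add atoms: tert-butyl(chloro)dimethylsilane, CC(C)(C)[Si](C)(C)Cl
Why: Imidazole-promoted silylation of a phenol is routine and masks the acidic OH that would otherwise destroy the acetylide in step 9 and the ketene acetal in step 10.

**Step 7**
Reactants: 11 methyl 3-[4-(tert-butyldimethylsilyloxy)-3-(3-methylbut-2-en-1-yl)phenyl]propanoate
Product: 12 3-[4-(tert-butyldimethylsilyloxy)-3-(3-methylbut-2-en-1-yl)phenyl]-N-methoxy-N-methylpropanamide
Conditions: MeNH(OMe)·HCl, iPrMgCl, THF, −20 → 0 °C; 0.5 M HCl, 0 °C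
Reagents that add atoms: N,O-dimethylhydroxylamine hydrochloride, CNOC.Cl
Why: The chloromagnesium amide made in the flask aminolyses the methyl ester directly to the Weinreb amide at low temperature, conditions under which the aryl silyl ether and the alkene are inert.

**Step 8**
Reactants: 13 2-(trimethylsilyl)ethanol; 14 trichloroethene
Product: 15 (E)-1,2-dichloro-1-[2-(trimethylsilyl)ethoxy]ethene
Conditions: KH (1.1 equiv), THF, 0 °C; then 14, −50 °C → rt
Reagents that add atoms: none
Why: The potassium alkoxide adds to dichloroethyne formed in the flask from trichloroethene (net addition–elimination), which is the established first stage of the trichloroethene route to alkynyl ethers and is general for primary alcohols.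

**Step 9**
Reactants: 15 (E)-1,2-dichloro-1-[2-(trimethylsilyl)ethoxy]ethene; 12 3-[4-(tert-butyldimethylsilyloxy)-3-(3-methylbut-2-en-1-yl)phenyl]-N-methoxy-N-methylpropanamide
Product: 18 5-[4-(tert-butyldimethylsilyloxy)-3-(3-methylbut-2-en-1-yl)phenyl]-1-[2-(trimethylsilyl)ethoxy]pent-1-yn-3-one, via chloroalkynyl ether 16 (not isolated), via lithium alkynyl ether 17 (not isolated)
Conditions: n-BuLi (2.0 equiv per 15), THF, −78 → −40 °C; then 12, −78 → −20 °C; AcOH, pH 7 phosphate buffer
Reagents that add atoms: none
Why: Dehydrochlorination and chlorine–lithium exchange convert the dichlorovinyl ether into the lithium alkoxyacetylide, and acylation of an acetylide by a Weinreb amide stops at the ynone because the chelated tetrahedral adduct collapses only on the buffered work-up.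

**Step 10**
Reactants: 7 [(1Z)-2-(6,6-dimethyl-5,6-dihydro-4H-pyran-2-yl)-1-methoxyethenyl]oxy-trimethylsilane; 18 5-[4-(tert-butyldimethylsilyloxy)-3-(3-methylbut-2-en-1-yl)phenyl]-1-[2-(trimethylsilyl)ethoxy]pent-1-yn-3-one
Product: 21 1-[7-hydroxy-2,2-dimethyl-5-[2-(trimethylsilyl)ethoxy]-3,4-dihydro-2H-chromen-6-yl]-3-[4-(tert-butyldimethylsilyloxy)-3-(3-methylbut-2-en-1-yl)phenyl]propan-1-one, via cycloadduct 19 (not isolated), via aryl trimethylsilyl ether 20 (not isolated)
Conditions: 7 (1.5 equiv), toluene, 25 → 70 °C, sealed tube, Ar; then 1 M HCl, THF, 0 °C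
Reagents that add atoms: none
Why: Proposed new method: the diene terminus C4a, the β-carbon of the cyclic enol ether and vinylogously activated by the ketene acetal, should attack the alkoxy-bearing electrophilic carbon C5 of the push–pull ynone, after which the allenolate carbon C6 bonds to the oxygen-stabilised cationic carbon C7, a strongly asynchronous or stepwise [4+2] cycloaddition leading to cyclohexa-1,4-diene 19. The closest known reaction type is the Diels–Alder benzannulation of 1,1-dialkoxy- and 1-alkoxy-1-silyloxy-3-oxygenated butadienes with acetylenic ketones and esters to give resorcinol derivatives, whereas a β-alkoxy ynone as dienophile and a diene whose enol ether lies in a dihydropyran are untested. Ring A closes in the intermolecular [4+2] mode, C4a–C5 forming first and C6–C7 completing the six-membered carbocycle, with the pyran already fused because C8a=C4a is its endocyclic enol ether double bond. Methanol is then lost across C4a–H and C7–OMe under the driving force of aromatisation to give aryl silyl ether 20, and the acidic work-up hydrolyses its O–SiMe3 bond. The stereocentres at C4a and C7 of 19 vanish on aromatisation, so the only selectivity needed is regiochemical, and it is secured by the polarity match between nucleophilic C4a and electrophilic C5, which places the acyl-bearing C6 next to C7 and leaves O1 on C8a. The bath is held at or below 70 °C because alkynyl ethers with β-hydrogens can fragment to ketenes by a retro-ene path at higher temperature.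

**Step 11**
Reactants: 21 1-[7-hydroxy-2,2-dimethyl-5-[2-(trimethylsilyl)ethoxy]-3,4-dihydro-2H-chromen-6-yl]-3-[4-(tert-butyldimethylsilyloxy)-3-(3-methylbut-2-en-1-yl)phenyl]propan-1-one
Product: 22 1-(5,7-dihydroxy-2,2-dimethyl-3,4-dihydro-2H-chromen-6-yl)-3-[4-hydroxy-3-(3-methylbut-2-en-1-yl)phenyl]propan-1-one (CNP0080516.0)
Conditions: Bu4NF (excess), DMF, 25 → 60 °C, Ar; AcOH
Reagents that add atoms: none
Why: Fluoride attacks silicon in both groups, cleaving the aryl silyl ether directly and the 2-(trimethylsilyl)ethyl ether by β-elimination to ethene and the phenoxide (fluoride-induced desilylative fragmentation); no acid is present, so the prenyl group and the chroman are untouched.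

**Compound list**
1 | ethyl 5-oxohexanoate | CCOC(=O)CCCC(C)=O | starting material
2 | ethyl 5-hydroxy-5-methylhexanoate | CCOC(=O)CCCC(C)(C)O | intermediate
3 | 6,6-dimethyloxan-2-one | CC1(C)CCCC(=O)O1 | intermediate
4 | methyl acetate | COC(C)=O | starting material
5 | methyl 2-(2-hydroxy-6,6-dimethyloxan-2-yl)acetate (racemic lactol) | COC(=O)CC1(O)CCCC(C)(C)O1 | intermediate
6 | methyl (2E)-2-(6,6-dimethyloxan-2-ylidene)acetate | COC(=O)/C=C1\CCCC(C)(C)O1 | intermediate
7 | [(1Z)-2-(6,6-dimethyl-5,6-dihydro-4H-pyran-2-yl)-1-methoxyethenyl]oxy-trimethylsilane | CO/C(O[Si](C)(C)C)=C/C1=CCCC(C)(C)O1 | intermediate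
8 | methyl 3-(4-hydroxyphenyl)propanoate | COC(=O)CCc1ccc(O)cc1 | starting material
9 | 1-bromo-3-methylbut-2-ene | CC(C)=CCBr | starting material
10 | methyl 3-[4-hydroxy-3-(3-methylbut-2-en-1-yl)phenyl]propanoate | COC(=O)CCc1ccc(O)c(CC=C(C)C)c1 | intermediate
11 | methyl 3-[4-(tert-butyldimethylsilyloxy)-3-(3-methylbut-2-en-1-yl)phenyl]propanoate | COC(=O)CCc1ccc(O[Si](C)(C)C(C)(C)C)c(CC=C(C)C)c1 | intermediate
12 | 3-[4-(tert-butyldimethylsilyloxy)-3-(3-methylbut-2-en-1-yl)phenyl]-N-methoxy-N-methylpropanamide | CON(C)C(=O)CCc1ccc(O[Si](C)(C)C(C)(C)C)c(CC=C(C)C)c1 | intermediate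
13 | 2-(trimethylsilyl)ethanol | C[Si](C)(C)CCO | starting material
14 | trichloroethene | ClC=C(Cl)Cl | starting material
15 | (E)-1,2-dichloro-1-[2-(trimethylsilyl)ethoxy]ethene | C[Si](C)(C)CCO/C(Cl)=C\Cl | intermediate
16 | 1-chloro-2-[2-(trimethylsilyl)ethoxy]ethyne | C[Si](C)(C)CCOC#CCl | intermediate
17 | lithium [2-(trimethylsilyl)ethoxy]ethynide | C[Si](C)(C)CCOC#C[Li] | intermediate
18 | 5-[4-(tert-butyldimethylsilyloxy)-3-(3-methylbut-2-en-1-yl)phenyl]-1-[2-(trimethylsilyl)ethoxy]pent-1-yn-3-one | C[Si](C)(C)CCOC#CC(=O)CCc1ccc(O[Si](C)(C)C(C)(C)C)c(CC=C(C)C)c1 | intermediate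
19 | 1-[7-methoxy-2,2-dimethyl-5-[2-(trimethylsilyl)ethoxy]-7-(trimethylsilyloxy)-3,4,4a,7-tetrahydro-2H-chromen-6-yl]-3-[4-(tert-butyldimethylsilyloxy)-3-(3-methylbut-2-en-1-yl)phenyl]propan-1-one (diastereomer mixture at C4a and C7) | C[Si](C)(C)CCOC1=C(C(=O)CCc2ccc(O[Si](C)(C)C(C)(C)C)c(CC=C(C)C)c2)C(OC)(O[Si](C)(C)C)C=C2OC(C)(C)CCC12 | intermediate
20 | 1-[2,2-dimethyl-5-[2-(trimethylsilyl)ethoxy]-7-(trimethylsilyloxy)-3,4-dihydro-2H-chromen-6-yl]-3-[4-(tert-butyldimethylsilyloxy)-3-(3-methylbut-2-en-1-yl)phenyl]propan-1-one | C[Si](C)(C)CCOc1c(C(=O)CCc2ccc(O[Si](C)(C)C(C)(C)C)c(CC=C(C)C)c2)c(O[Si](C)(C)C)cc2c1CCC(C)(C)O2 | intermediate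
21 | 1-[7-hydroxy-2,2-dimethyl-5-[2-(trimethylsilyl)ethoxy]-3,4-dihydro-2H-chromen-6-yl]-3-[4-(tert-butyldimethylsilyloxy)-3-(3-methylbut-2-en-1-yl)phenyl]propan-1-one | C[Si](C)(C)CCOc1c(C(=O)CCc2ccc(O[Si](C)(C)C(C)(C)C)c(CC=C(C)C)c2)c(O)cc2c1CCC(C)(C)O2 | intermediate
22 | 1-(5,7-dihydroxy-2,2-dimethyl-3,4-dihydro-2H-chromen-6-yl)-3-[4-hydroxy-3-(3-methylbut-2-en-1-yl)phenyl]propan-1-one | CC(C)=CCc1cc(CCC(=O)c2c(O)cc3c(c2O)CCC(C)(C)O3)ccc1O | target

**Totals**
Total step count: 11. Longest linear sequence: 6 steps (steps 1–4, 10, 11, or steps 5–7, 9, 10, 11).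

**Steps most likely to fail**

Step 10 (proposed new method). The donor-substituted ynone may be too weak a dienophile, so that hydrolysis or silyl transfer of the ketene acetal, or thermal fragmentation of the alkynyl ether, outruns the cycloaddition; conjugate addition may also stop at an open-chain adduct. The fallback uses known aryl-metal chemistry, leaves the route at Weinreb amide 12 and rejoins it at target 22. Phloroglucinol and 2-methylbut-3-en-2-ol (BF3·OEt2, dioxane) should give 2,2-dimethyl-3,4-dihydro-2H-chromene-5,7-diol F1, which is protected (MOMCl, iPr2NEt, CH2Cl2) as 5,7-bis(methoxymethoxy)-2,2-dimethyl-3,4-dihydro-2H-chromene F2. Directed ortho-lithiation (n-BuLi, THF, 0 °C) is expected at C6, the position flanked by both acetal oxygens, giving [5,7-bis(methoxymethoxy)-2,2-dimethyl-3,4-dihydro-2H-chromen-6-yl]lithium F3. Addition of F3 to 12 should give 1-[5,7-bis(methoxymethoxy)-2,2-dimethyl-3,4-dihydro-2H-chromen-6-yl]-3-[4-(tert-butyldimethylsilyloxy)-3-(3-methylbut-2-en-1-yl)phenyl]propan-1-one F4. Dilute HCl in MeOH removes both acetals while the ring B phenol is still silylated, giving 3-[4-(tert-butyldimethylsilyloxy)-3-(3-methylbut-2-en-1-yl)phenyl]-1-(5,7-dihydroxy-2,2-dimethyl-3,4-dihydro-2H-chromen-6-yl)propan-1-one F5, and Bu4NF/AcOH in THF at 0 °C then gives 22.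

Step 11. The 2-(trimethylsilyl)ethyl ether may fragment only sluggishly, because the departing aryloxide sits on a hindered ring that already carries a phenoxide, and prolonged heating in basic fluoride may degrade the polyphenol. The fallback starts from 21 and rejoins at 22, replacing fluoride attack by a chelation-driven Lewis-acid fragmentation. Bu4NF/AcOH in THF at 0 °C removes only the aryl silyl ether and gives 1-[7-hydroxy-2,2-dimethyl-5-[2-(trimethylsilyl)ethoxy]-3,4-dihydro-2H-chromen-6-yl]-3-[4-hydroxy-3-(3-methylbut-2-en-1-yl)phenyl]propan-1-one F6. MgBr2·OEt2 in CH2Cl2 at rt, bound between the ketone and the C5 ether oxygen, should then expel ethene and bromotrimethylsilane, as it does with related β-silylethyl protecting groups, and aqueous work-up gives 22.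

Step 5. O-alkylation and double C-alkylation of the phenoxide may consume most of the material, leaving little mono-ortho-prenyl phenol. The fallback starts from 8 and rejoins at 10 through a sigmatropic route that fixes the ortho position. Copper-catalysed O-propargylation (3-chloro-3-methylbut-1-yne, CuCl2·2H2O cat., DBU, MeCN, 0 °C) gives methyl 3-[4-(2-methylbut-3-yn-2-yloxy)phenyl]propanoate F7. Semi-hydrogenation (H2, Pd/CaCO3 poisoned with Pb(OAc)2, quinoline, EtOAc) gives methyl 3-[4-(2-methylbut-3-en-2-yloxy)phenyl]propanoate F8. Aromatic Claisen rearrangement (N,N-diethylaniline, 140 °C) then delivers the linear prenyl group to the ortho carbon and gives 10.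

**Further compounds**
F1 | step 10 | 2,2-dimethyl-3,4-dihydro-2H-chromene-5,7-diol | CC1(C)CCc2c(O)cc(O)cc2O1
F2 | step 10 | 5,7-bis(methoxymethoxy)-2,2-dimethyl-3,4-dihydro-2H-chromene | COCOc1cc(OCOC)c2c(c1)OC(C)(C)CC2
F3 | step 10 | [5,7-bis(methoxymethoxy)-2,2-dimethyl-3,4-dihydro-2H-chromen-6-yl]lithium | [Li]c1c(OCOC)cc2c(c1OCOC)CCC(C)(C)O2
F4 | step 10 | 1-[5,7-bis(methoxymethoxy)-2,2-dimethyl-3,4-dihydro-2H-chromen-6-yl]-3-[4-(tert-butyldimethylsilyloxy)-3-(3-methylbut-2-en-1-yl)phenyl]propan-1-one | COCOc1cc2c(c(OCOC)c1C(=O)CCc1ccc(O[Si](C)(C)C(C)(C)C)c(CC=C(C)C)c1)CCC(C)(C)O2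
F5 | step 10 | 3-[4-(tert-butyldimethylsilyloxy)-3-(3-methylbut-2-en-1-yl)phenyl]-1-(5,7-dihydroxy-2,2-dimethyl-3,4-dihydro-2H-chromen-6-yl)propan-1-one | CC(C)=CCc1cc(CCC(=O)c2c(O)cc3c(c2O)CCC(C)(C)O3)ccc1O[Si](C)(C)C(C)(C)C
F6 | step 11 | 1-[7-hydroxy-2,2-dimethyl-5-[2-(trimethylsilyl)ethoxy]-3,4-dihydro-2H-chromen-6-yl]-3-[4-hydroxy-3-(3-methylbut-2-en-1-yl)phenyl]propan-1-one | C[Si](C)(C)CCOc1c(C(=O)CCc2ccc(O)c(CC=C(C)C)c2)c(O)cc2c1CCC(C)(C)O2
F7 | step 5 | methyl 3-[4-(2-methylbut-3-yn-2-yloxy)phenyl]propanoate | COC(=O)CCc1ccc(OC(C)(C)C#C)cc1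
F8 | step 5 | methyl 3-[4-(2-methylbut-3-en-2-yloxy)phenyl]propanoate | COC(=O)CCc1ccc(OC(C)(C)C=C)cc1
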